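## Structural features

The target is procyanidin B3 3,3'-di-O-gallate: two (2R,3S)-flavan-3-ol (catechin) units, each esterified at O3 by a 3,4,5-trihydroxybenzoyl group, joined by one bond from C4 of the upper unit to C8' of the lower unit. Each unit has a phloroglucinol-type benzo ring (ring A above, ring D below) fused to a dihydropyran (ring C above: O1–C2–C3–C4–C4a–C8a; ring F below) that carries a catechol ring (B, E) on C2. The upper unit has three contiguous stereocentres, C2 (R), C3 (S) and C4 (S), 2,3-trans and 3,4-trans, so the aryl groups on C2 and C4 are cis and all three substituents are equatorial; the lower unit has C2' (R) and C3' (S) next to the C4' methylene. Fragile groups are the ten free phenols (catechol and pyrogallol, sensitive to air and base), the two esters, the benzylic O1–C2 ethers (epimerised by acid or base) and the interflavan bond, which acid cleaves to a C4 cation. The real difficulty is C4: it is doubly benzylic, flanked by four ortho oxygen substituents, must be bonded to C8' and not C6', and must have the 4S configuration next to a hindered ester. The key step exploits the fact that O1 is a phenolic oxygen of ring A and C4 is benzylic to rings A and D: O1–C8a–C4a–C4 is the skeleton of an ortho-quinone methide carrying ring D on its methide carbon, and C2–C3, with ring B on C2 and the ester oxygen on C3, is an (E)-styryl ester.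

## Logic of the disconnections

**20 to 19.** The fourteen O–CH2Ph bonds are cut. One protecting group for all phenols allows a single neutral hydrogenolysis at the end, which the esters, the O1–C2 ethers and the C4–C8' bond tolerate. The demand is that every earlier step tolerates benzyl ethers and that nothing basic, acidic or oxidising follows deprotection.

**19 to 12 and 17 (through 18).** The O1–C2 and C3–C4 bonds of ring C are cut. In one sentence: ring C of the upper unit is made by a [4+2] cycloaddition of the ortho-quinone methide 18, formed from 12, with the enol ester 17. This removes the ring, all three upper stereocentres and the upper ester at once; 12 has no stereocentre in its upper half and 17 is achiral. The forward step must deliver the regiochemistry (ester carbon to C4, O1 to the benzylic carbon), the endo mode on the E methide, one face of C4, and closure through one phenol only.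

**17 to 16 and 10; 16 to 14; 14 to 13.** The vinyl C–O bond of the enol ester is cut, then the C–B bond, then the alkyne is traced to an aldehyde. The E geometry must be defined because it becomes the 2,3-trans relation. Syn hydroboration of the alkyne sets it; the C–O coupling must retain it.

**12 to 11; 11 to 9 and 10.** The O–allyl bond is cut, then the ester C–O bond at O3'. The free phenol next to the carbinol is unmasked last because that pair is the labile quinone methide precursor. The ester is placed while the phenol is still masked. The demand is selective acylation of the C3' hydroxyl in the presence of the diaryl carbinol.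

**9 to 4 and 6 (through 7 and 8).** The bond between the carbinol carbon (the future C4) and C8' is cut. The aldehyde carbon of 6 becomes C4, and the bromine of 4 fixes the C8' regiochemistry without a Friedel–Crafts step. The demand is addition of a di-ortho-substituted aryllithium to a di-ortho-substituted aldehyde, with O3' protected and then released.

**4 to 3 to 2 to 1; 6 to 5.** O–Si, C–Br and O–benzyl bonds are cut back to the natural flavanol, which supplies C2' and C3' of the lower unit. The O–allyl bond of 6 is cut back to a regiodefined salicylaldehyde. The demands are C8 over C6 selectivity in the bromination and an allyl group orthogonal to benzyl, silyl and ester groups.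

## Other disconnections considered

**Alternative 1:** cut C4–C8' (the first plan that comes to mind). Forward key step: Lewis acid (TMSOTf or Yb(OTf)3) ionisation of the C4 ether A1 and Friedel–Crafts capture by C8 of the nucleophile A2, giving 19 directly. This route is shorter in steps, and that is conceded. The chosen plan is preferred on other grounds. In the Friedel–Crafts coupling the product remains a C8/C6 nucleophile and A1 can condense with itself, so oligomers form unless A2 is used in excess. The C8' over C6' selectivity rests on a modest steric bias. The O3 ester of A1 can participate at the C4 cation. Only flavanols from the natural pool can serve as the upper unit. The chosen plan fixes C8' by a bromine, builds the upper unit from achiral parts and sets C2, C3 and C4 in one operation.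

**Alternative 2:** cut O1'–C2' and C3'–C4' of ring F, the same cycloaddition applied to the lower unit. Forward key step: acid ionisation of the hydroxymethyl phenol A3 to the unsubstituted quinone methide A4 and [4+2] capture by 17. This leaves the interflavan bond and C4 to a conventional arylation of a C4 cation by a phloroglucinol derivative, so the hardest centre gains nothing. A4 has no substituent on its methide carbon, so it dimerises readily and a chiral acid has little to hold; C2' and C3' would then be set on the alkene faces with no nearby control element. The three free positions of the phloroglucinol ring in A3 would also have to be differentiated.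

**Alternative 3:** cut C4–C8' in a lactone and build C2 and C3 afterwards. Forward key step: asymmetric conjugate addition of the C8 boronic acid A5 to the coumarin A6 with Rh(acac)(C2H4)2 and a chiral bisphosphine, giving the 4-aryl dihydrocoumarin A7. The lactone is then converted through its enol triflate and a Suzuki–Miyaura coupling into the flav-2-ene A8, and hydroboration–oxidation anti to the C4 aryl group sets C2 and C3. The three stereocentres are set in two separate operations, followed by desilylation and two esterifications. A5 is a di-ortho-substituted, electron-rich boronic acid prone to protodeboronation, and the β-carbon of A6 lies next to the peri benzyloxy group. The sequence is longer than the chosen one after its first C–C bond, and that bond is its weakest step.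

Key step: step 11

Assumptions (remarks on the chemistry):
- Compound 5 is taken as a catalogue compound; it is otherwise one step (BnBr, K2CO3) from 2,4,6-trihydroxybenzaldehyde.
- The sense of induction of the binaphthyl phosphoric acid on 18 cannot be derived with certainty. The acid is used as the enantiomer that proves to be the matched catalyst for the Re face of C4.

## Steps

Step 1
Reactants: 1 (+)-catechin [(2R,3S)-2-(3,4-dihydroxyphenyl)chromane-3,5,7-triol]
Product: 2 5,7,3',4'-tetra-O-benzyl-(+)-catechin
Conditions: BnBr (4.4 equiv), K2CO3, DMF, 0 °C to rt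
Reagents that add atoms: benzyl bromide, BrCc1ccccc1
Why: Williamson etherification; carbonate deprotonates the four phenols but not the secondary C3 hydroxyl, and C2 and C3 are untouched.

Step 2
Reactants: 2 5,7,3',4'-tetra-O-benzyl-(+)-catechin
Product: 3 8-bromo-5,7,3',4'-tetra-O-benzyl-(+)-catechin
Conditions: NBS (1.0 equiv), CH2Cl2, –78 °C to rt
Reagents that add atoms: N-bromosuccinimide, O=C1CCC(=O)N1Br
Why: Electrophilic aromatic bromination of the most electron-rich ring; C8 (between O1 and one benzyloxy group) should react in preference to C6 (between two benzyloxy groups), the usual bias of 5,7-di-O-benzyl flavan-3-ols.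

Step 3
Reactants: 3 8-bromo-5,7,3',4'-tetra-O-benzyl-(+)-catechin
Product: 4 8-bromo-3-O-(tert-butyldimethylsilyl)-5,7,3',4'-tetra-O-benzyl-(+)-catechin
Conditions: TBSCl, imidazole, DMF, rt
Reagents that add atoms: tert-butyldimethylsilyl chloride, CC(C)(C)[Si](C)(C)Cl
Why: Standard silylation of the secondary alcohol; it removes the acidic proton before the bromine–lithium exchange.

Step 4
Reactants: 5 2,4-bis(benzyloxy)-6-hydroxybenzaldehyde
Product: 6 2-(allyloxy)-4,6-bis(benzyloxy)benzaldehyde
Conditions: allyl bromide, K2CO3, DMF, 60 °C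
Reagents that add atoms: allyl bromide, C=CCBr
Why: Williamson etherification of the chelated phenol; the allyl group marks the oxygen that becomes O1 and is orthogonal to benzyl, silyl and ester groups.

Step 5
Reactants: 4 8-bromo-3-O-(tert-butyldimethylsilyl)-5,7,3',4'-tetra-O-benzyl-(+)-catechin; 6 2-(allyloxy)-4,6-bis(benzyloxy)benzaldehyde
Product: 9 8-{[2-(allyloxy)-4,6-bis(benzyloxy)phenyl](hydroxy)methyl}-5,7,3',4'-tetra-O-benzyl-(+)-catechin (both carbinol epimers), via aryllithium 7 (not isolated), via lithium alkoxide 8 (not isolated)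
Conditions: n-BuLi (1.05 equiv), THF, –78 °C; 6, –78 to –20 °C; then TBAF (3 equiv), 0 °C to rt; aq NH4Cl
Reagents that add atoms: none
Why: Bromine–lithium exchange at C8 followed by 1,2-addition to the aldehyde forms the C4–C8' bond with the regiochemistry fixed by the bromine; fluoride then removes the silyl group in the same flask. The carbinol centre forms without control, which does not matter because it is planarised in step 11.

Step 6
Reactants: 9 the diol from step 5; 10 3,4,5-tris(benzyloxy)benzoic acid
Product: 11 3-O-[3,4,5-tris(benzyloxy)benzoyl] ester of 9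
Conditions: DCC, DMAP (1.0 equiv), CH2Cl2, 0 °C to rt
Reagents that add atoms: none
Why: Steglich esterification; the C3' hydroxyl is an ordinary secondary alcohol, whereas the diaryl carbinol is shielded by four ortho oxygen substituents and should not be acylated by the bulky acylpyridinium. A full equivalent of DMAP keeps the medium basic so that the carbinol is not ionised.

Step 7
Reactants: 11 the monoester from step 6
Product: 12 8-{[2,4-bis(benzyloxy)-6-hydroxyphenyl](hydroxy)methyl}-5,7,3',4'-tetra-O-benzyl-(+)-catechin 3-O-[3,4,5-tris(benzyloxy)benzoate] (both carbinol epimers)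
Conditions: Pd(PPh3)4 (5 mol%), morpholine (5 equiv), THF, rt; filtration through Et3N-deactivated silica, used at once
Reagents that add atoms: none
Why: Tsuji–Trost deallylation; zerovalent palladium ionises the aryl allyl ether and morpholine traps the allyl group under neutral to basic conditions that leave the ester, the benzyl ethers and the acid-labile carbinol intact.

Step 8
Reactants: 13 3,4-bis(benzyloxy)benzaldehyde
Product: 14 1,2-bis(benzyloxy)-4-ethynylbenzene
Conditions: dimethyl (1-diazo-2-oxopropyl)phosphonate, K2CO3, MeOH, rt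
Reagents that add atoms: dimethyl (1-diazo-2-oxopropyl)phosphonate, CC(=O)C(=[N+]=[N-])P(=O)(OC)OC
Why: Seyferth–Gilbert homologation with the Ohira–Bestmann reagent converts the aromatic aldehyde into the terminal alkyne under mild base.

Step 9
Reactants: 14 1,2-bis(benzyloxy)-4-ethynylbenzene
Product: 16 potassium (E)-[2-(3,4-bis(benzyloxy)phenyl)ethenyl]trifluoroborate, via alkenyl catecholboronate 15 (not isolated)
Conditions: catecholborane (1.5 equiv), THF, 65 °C; then aq KHF2, MeOH, rt
Reagents that add atoms: catecholborane, [H]B1Oc2ccccc2O1; potassium hydrogen difluoride, [K+].F[H-]F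
Why: Syn, anti-Markovnikov hydroboration of the aryl alkyne fixes the E geometry; fluoride exchange gives the stable crystalline trifluoroborate.

Step 10
Reactants: 16 potassium (E)-[2-(3,4-bis(benzyloxy)phenyl)ethenyl]trifluoroborate; 10 3,4,5-tris(benzyloxy)benzoic acid
Product: 17 (E)-2-[3,4-bis(benzyloxy)phenyl]ethenyl 3,4,5-tris(benzyloxy)benzoate
Conditions: CuBr (10 mol%), DMAP (20 mol%), 4 Å MS, O2 (1 atm), CH2Cl2, 40 °C
Reagents that add atoms: none
Why: Chan–Lam oxidative C–O coupling of an alkenyl trifluoroborate with a carboxylic acid; the C–O bond forms at the boron-bearing carbon with retention of the alkene geometry, so the E enol ester is obtained without an enolisation step.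

Step 11
Reactants: 12 the ortho-hydroxy diaryl carbinol from step 7; 17 (E)-2-[3,4-bis(benzyloxy)phenyl]ethenyl 3,4,5-tris(benzyloxy)benzoate
Product: 19 tetradeca-O-benzyl procyanidin B3 3,3'-di-O-gallate (upper unit 2R,3S,4S; lower unit 2R,3S), via ortho-quinone methide 18 (not isolated)
Conditions: 3,3'-bis(2,4,6-triisopropylphenyl)-1,1'-binaphthyl-2,2'-diyl hydrogen phosphate [TRIP] (10 mol%, the enantiomer that delivers the 2R,3S,4S upper unit), 17 (2 equiv), 5 Å MS, CH2Cl2, –30 to 0 °C, 12 added over 4 h
Reagents that add atoms: none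
Why: The acid ionises the doubly benzylic carbinol of 12 to the hydrogen-bonded ortho-quinone methide 18 (the sieves take up the water), which reacts as an electron-poor 1-oxadiene (O=C8a–C4a=C4) with the electron-rich alkene of 17 in an inverse-electron-demand hetero-Diels–Alder reaction; the closest known reaction type is the Brønsted-acid-catalysed [4+2] cycloaddition of ortho-quinone methides from ortho-hydroxybenzhydrols with styrenes, which gives cis-2,4-diarylchromans. Ring C is closed in the [4+2] mode, with C3–C4 formed ahead of O1–C2 in an asynchronous transition state, so a stepwise variant ends in the same ring by 6-endo capture of the C2 benzylic cation by the phenol oxygen. Regiochemistry rests on the 3,4-bis(benzyloxy)phenyl group being a much stronger cation-stabilising group than the ester oxygen, whose lone pair is engaged by its carbonyl: the ester-bearing carbon is the nucleophilic terminus and bonds to C4, and O1 bonds to the benzylic carbon. C2 and C3 come out trans because the E alkene adds suprafacially, and closure of a cation would also give the diequatorial arrangement. C4 is set relative to C3 by the E geometry of 18 (the Z form, reached through the diarylmethyl cation, is blocked as a diene by its inside aryl group) and by the endo position of the catechol aryl over the oxadiene, which puts the aryl groups on C2 and C4 cis and the ester trans to both, the all-equatorial isomer. The absolute configuration is set by the chiral phosphate held on the oxygen of 18, its enantiomer being chosen to leave the Re face of C4 (priorities C4a, C8', H) open to C3 of 17 and so give 2R,3S,4S; the lower-unit stereocentres lie four bonds from C4, so their own bias should be small, and a wrong-face adduct is a separable diastereomer. The step needs site selectivity, secured by O8a being the only free phenol (O7' is benzylated, so no pyran can close onto ring D), and chemoselectivity against Friedel–Crafts self-condensation of 18 at the free C6 and C8 positions of ring A, for which the excess of 17, the slow addition of 12 and the four ortho substituents around C4 are relied on.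

Step 12
Reactants: 19 tetradeca-O-benzyl procyanidin B3 3,3'-di-O-gallate
Product: 20 procyanidin B3 3,3'-di-O-gallate (CNP0281991.3)
Conditions: H2 (1 atm), Pd(OH)2/C, THF/MeOH (1:1), rt; filtration under argon, Sephadex LH-20, lyophilisation
Reagents that add atoms: none
Why: Neutral hydrogenolysis cleaves the fourteen benzyl ethers; the esters, the O1–C2 ring ethers and the C4–C8' bond are expected to survive, as is usual for benzylated flavan-3-ol gallates, and no stereocentre is touched.

## Compound list

1 | (+)-catechin | O[C@H]1Cc2c(O)cc(O)cc2O[C@@H]1c1ccc(O)c(O)c1 | starting material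
2 | 5,7,3',4'-tetra-O-benzyl-(+)-catechin | O[C@H]1Cc2c(OCc3ccccc3)cc(OCc3ccccc3)cc2O[C@@H]1c1ccc(OCc2ccccc2)c(OCc2ccccc2)c1 | intermediate
3 | 8-bromo-5,7,3',4'-tetra-O-benzyl-(+)-catechin | O[C@H]1Cc2c(OCc3ccccc3)cc(OCc3ccccc3)c(Br)c2O[C@@H]1c1ccc(OCc2ccccc2)c(OCc2ccccc2)c1 | intermediate
4 | 8-bromo-3-O-(tert-butyldimethylsilyl)-5,7,3',4'-tetra-O-benzyl-(+)-catechin | CC(C)(C)[Si](C)(C)O[C@H]1Cc2c(OCc3ccccc3)cc(OCc3ccccc3)c(Br)c2O[C@@H]1c1ccc(OCc2ccccc2)c(OCc2ccccc2)c1 | intermediate
5 | 2,4-bis(benzyloxy)-6-hydroxybenzaldehyde | O=Cc1c(O)cc(OCc2ccccc2)cc1OCc1ccccc1 | starting material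
6 | 2-(allyloxy)-4,6-bis(benzyloxy)benzaldehyde | O=Cc1c(OCC=C)cc(OCc2ccccc2)cc1OCc1ccccc1 | intermediate
7 | 8-lithio-3-O-(tert-butyldimethylsilyl)-5,7,3',4'-tetra-O-benzyl-(+)-catechin | CC(C)(C)[Si](C)(C)O[C@H]1Cc2c(OCc3ccccc3)cc(OCc3ccccc3)c([Li])c2O[C@@H]1c1ccc(OCc2ccccc2)c(OCc2ccccc2)c1 | intermediate (not isolated)
8 | lithium alkoxide of the 3-O-silyl diaryl carbinol (adduct of 7 and 6, both carbinol epimers) | [Li+].[O-]C(c1c(OCC=C)cc(OCc2ccccc2)cc1OCc1ccccc1)c1c(OCc2ccccc2)cc(OCc2ccccc2)c2c1O[C@H](c1ccc(OCc3ccccc3)c(OCc3ccccc3)c1)[C@@H](O[Si](C)(C)C(C)(C)C)C2 | intermediate (not isolated)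
9 | 8-{[2-(allyloxy)-4,6-bis(benzyloxy)phenyl](hydroxy)methyl}-5,7,3',4'-tetra-O-benzyl-(+)-catechin (both carbinol epimers) | OC(c1c(OCC=C)cc(OCc2ccccc2)cc1OCc1ccccc1)c1c(OCc2ccccc2)cc(OCc2ccccc2)c2c1O[C@H](c1ccc(OCc3ccccc3)c(OCc3ccccc3)c1)[C@@H](O)C2 | intermediate
10 | 3,4,5-tris(benzyloxy)benzoic acid | OC(=O)c1cc(OCc2ccccc2)c(OCc2ccccc2)c(OCc2ccccc2)c1 | starting material
11 | 3-O-[3,4,5-tris(benzyloxy)benzoyl] ester of 9 (both carbinol epimers) | OC(c1c(OCC=C)cc(OCc2ccccc2)cc1OCc1ccccc1)c1c(OCc2ccccc2)cc(OCc2ccccc2)c2c1O[C@H](c1ccc(OCc3ccccc3)c(OCc3ccccc3)c1)[C@@H](OC(=O)c1cc(OCc3ccccc3)c(OCc3ccccc3)c(OCc3ccccc3)c1)C2 | intermediate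
12 | 8-{[2,4-bis(benzyloxy)-6-hydroxyphenyl](hydroxy)methyl}-5,7,3',4'-tetra-O-benzyl-(+)-catechin 3-O-[3,4,5-tris(benzyloxy)benzoate] (both carbinol epimers) | OC(c1c(O)cc(OCc2ccccc2)cc1OCc1ccccc1)c1c(OCc2ccccc2)cc(OCc2ccccc2)c2c1O[C@H](c1ccc(OCc3ccccc3)c(OCc3ccccc3)c1)[C@@H](OC(=O)c1cc(OCc3ccccc3)c(OCc3ccccc3)c(OCc3ccccc3)c1)C2 | intermediate
13 | 3,4-bis(benzyloxy)benzaldehyde | O=Cc1ccc(OCc2ccccc2)c(OCc2ccccc2)c1 | starting material
14 | 1,2-bis(benzyloxy)-4-ethynylbenzene | C#Cc1ccc(OCc2ccccc2)c(OCc2ccccc2)c1 | intermediate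
15 | 2-[(E)-2-(3,4-bis(benzyloxy)phenyl)ethenyl]-1,3,2-benzodioxaborole | c1ccc2OB(/C=C/c3ccc(OCc4ccccc4)c(OCc4ccccc4)c3)Oc2c1 | intermediate (not isolated)
16 | potassium (E)-[2-(3,4-bis(benzyloxy)phenyl)ethenyl]trifluoroborate | [K+].F[B-](F)(F)/C=C/c1ccc(OCc2ccccc2)c(OCc2ccccc2)c1 | intermediate
17 | (E)-2-[3,4-bis(benzyloxy)phenyl]ethenyl 3,4,5-tris(benzyloxy)benzoate | O=C(O/C=C/c1ccc(OCc2ccccc2)c(OCc2ccccc2)c1)c1cc(OCc2ccccc2)c(OCc2ccccc2)c(OCc2ccccc2)c1 | intermediate
18 | (E)-ortho-quinone methide: 3,5-bis(benzyloxy)-6-(arylmethylidene)cyclohexa-2,4-dien-1-one, aryl = C8 of the lower unit of 12 | O=C1C=C(OCc2ccccc2)C=C(OCc2ccccc2)/C1=C\c1c(OCc2ccccc2)cc(OCc2ccccc2)c2c1O[C@H](c1ccc(OCc3ccccc3)c(OCc3ccccc3)c1)[C@@H](OC(=O)c1cc(OCc3ccccc3)c(OCc3ccccc3)c(OCc3ccccc3)c1)C2 | intermediate (not isolated)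
19 | tetradeca-O-benzyl procyanidin B3 3,3'-di-O-gallate | O=C(O[C@H]1[C@H](c2c(OCc3ccccc3)cc(OCc3ccccc3)c3c2O[C@H](c2ccc(OCc4ccccc4)c(OCc4ccccc4)c2)[C@@H](OC(=O)c2cc(OCc4ccccc4)c(OCc4ccccc4)c(OCc4ccccc4)c2)C3)c2c(OCc3ccccc3)cc(OCc3ccccc3)cc2O[C@@H]1c1ccc(OCc2ccccc2)c(OCc2ccccc2)c1)c1cc(OCc2ccccc2)c(OCc2ccccc2)c(OCc2ccccc2)c1 | intermediate
20 | procyanidin B3 3,3'-di-O-gallate (CNP0281991.3) | O=C(O[C@H]1[C@H](c2c(O)cc(O)c3c2O[C@H](c2ccc(O)c(O)c2)[C@@H](OC(=O)c2cc(O)c(O)c(O)c2)C3)c2c(O)cc(O)cc2O[C@@H]1c1ccc(O)c(O)c1)c1cc(O)c(O)c(O)c1 | target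

## Step count and least certain steps

Total step count: 12. Longest linear sequence: 8 steps (1, 2, 3, 5, 6, 7, 11, 12).

**Step 11 (key step).** Four things may go wrong.
- Slow capture: 18 is stabilised by two trioxygenated rings and hindered at C4, and 17 is a weak nucleophile, so Friedel–Crafts self-condensation of 18 may outrun the cycloaddition.
- Poor facial selectivity: 17 has no hydrogen-bond donor and binds the catalyst only through 18.
- Partial reversal of regiochemistry, if the acyloxy group competes with the aryl group as donor.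
- Erosion of the 3,4-trans relation, if an exo or open transition state competes.

Fallback, from 2 back to 19, by the conventional interflavan coupling. DDQ and 2-ethoxyethanol in CH2Cl2 oxidise C4 of 2 to 4-(2-ethoxyethoxy)-5,7,3',4'-tetra-O-benzylcatechin F1 (either C4 epimer serves). TMSOTf at –78 °C ionises F1 in the presence of an excess of 2, and C8 attacks the C4 cation trans to O3 to give octa-O-benzyl procyanidin B3 F2. Esterification of both hydroxyls of F2 with 10 (DCC, DMAP) gives 19.

**Step 7.** The ortho-hydroxy diaryl carbinol may lose its hydroxyl by ionisation during deallylation or isolation, and the quinone methide would then oligomerise before 17 is present. Fallback, from 11 back to 19, by oxidative generation of 18 from a stable diarylmethane. Ionic hydrogenation of 11 (Et3SiH, TFA, CH2Cl2, –40 °C) gives the diarylmethane allyl ether F3. Pd(PPh3)4 and morpholine give the 2-benzylphenol F4. Ag2O oxidises F4 to 18 under neutral conditions; after filtration, 17 and the phosphoric acid are added as in step 11 to give 19.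

**Step 6.** The carbinol may be acylated or ionised in competition with esterification of the C3' hydroxyl, because the carboxylic acid can protonate a carbinol that gives so stable a cation. Fallback, from 4 back to 12, placing the ester before the carbinol exists. Bromine–lithium exchange of 4 and DMF give 8-formyl-3-O-(tert-butyldimethylsilyl)-5,7,3',4'-tetra-O-benzylcatechin F5. TBAF gives 8-formyl-5,7,3',4'-tetra-O-benzylcatechin F6. DCC and DMAP with 10 give its 3-O-[3,4,5-tris(benzyloxy)benzoate] F7. Bromomagnesium 3,5-bis(benzyloxy)phenoxide F8 (from commercial 3,5-bis(benzyloxy)phenol and EtMgBr) then adds to the aldehyde of F7 in toluene through a six-membered magnesium chelate, specifically at the position ortho to the phenoxide oxygen, to give 12 without an allyl group.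

**Step 10.** Protodeboronation or homocoupling of the electron-rich alkenyl borate may outrun C–O coupling with the bulky acid, or the alkene geometry may erode. Fallback, from 14 and 10 back to 17, by enol acylation. Hydroboration of 14 with Cy2BH and oxidation with NaBO3 give 2-[3,4-bis(benzyloxy)phenyl]acetaldehyde F9. Oxalyl chloride and catalytic DMF convert 10 into 3,4,5-tris(benzyloxy)benzoyl chloride F10. O-acylation of the enolate of F9 with F10 (Et3N, DMAP, CH2Cl2) gives 17 together with its Z isomer; the E isomer, the more stable one, is separated by chromatography.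

## Further compounds

F1 | step 11 | 4-(2-ethoxyethoxy)-5,7,3',4'-tetra-O-benzylcatechin (C4 epimers) | O[C@H]1C(OCCOCC)c2c(OCc3ccccc3)cc(OCc3ccccc3)cc2O[C@@H]1c1ccc(OCc2ccccc2)c(OCc2ccccc2)c1
F2 | step 11 | octa-O-benzyl procyanidin B3 | O[C@H]1[C@H](c2c(OCc3ccccc3)cc(OCc3ccccc3)c3c2O[C@H](c2ccc(OCc4ccccc4)c(OCc4ccccc4)c2)[C@@H](O)C3)c2c(OCc3ccccc3)cc(OCc3ccccc3)cc2O[C@@H]1c1ccc(OCc2ccccc2)c(OCc2ccccc2)c1
F3 | step 7 | diarylmethane allyl ether (11 with CH2 in place of CHOH) | C(c1c(OCC=C)cc(OCc2ccccc2)cc1OCc1ccccc1)c1c(OCc2ccccc2)cc(OCc2ccccc2)c2c1O[C@H](c1ccc(OCc3ccccc3)c(OCc3ccccc3)c1)[C@@H](OC(=O)c1cc(OCc3ccccc3)c(OCc3ccccc3)c(OCc3ccccc3)c1)C2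
F4 | step 7 | 2-benzylphenol (12 with CH2 in place of CHOH) | C(c1c(O)cc(OCc2ccccc2)cc1OCc1ccccc1)c1c(OCc2ccccc2)cc(OCc2ccccc2)c2c1O[C@H](c1ccc(OCc3ccccc3)c(OCc3ccccc3)c1)[C@@H](OC(=O)c1cc(OCc3ccccc3)c(OCc3ccccc3)c(OCc3ccccc3)c1)C2
F5 | step 6 | 8-formyl-3-O-(tert-butyldimethylsilyl)-5,7,3',4'-tetra-O-benzylcatechin | O=Cc1c(OCc2ccccc2)cc(OCc2ccccc2)c2c1O[C@H](c1ccc(OCc3ccccc3)c(OCc3ccccc3)c1)[C@@H](O[Si](C)(C)C(C)(C)C)C2
F6 | step 6 | 8-formyl-5,7,3',4'-tetra-O-benzylcatechin | O=Cc1c(OCc2ccccc2)cc(OCc2ccccc2)c2c1O[C@H](c1ccc(OCc3ccccc3)c(OCc3ccccc3)c1)[C@@H](O)C2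
F7 | step 6 | 8-formyl-5,7,3',4'-tetra-O-benzylcatechin 3-O-[3,4,5-tris(benzyloxy)benzoate] | O=Cc1c(OCc2ccccc2)cc(OCc2ccccc2)c2c1O[C@H](c1ccc(OCc3ccccc3)c(OCc3ccccc3)c1)[C@@H](OC(=O)c1cc(OCc3ccccc3)c(OCc3ccccc3)c(OCc3ccccc3)c1)C2
F8 | step 6 | bromomagnesium 3,5-bis(benzyloxy)phenoxide | Br[Mg]Oc1cc(OCc2ccccc2)cc(OCc2ccccc2)c1
F9 | step 10 | 2-[3,4-bis(benzyloxy)phenyl]acetaldehyde | O=CCc1ccc(OCc2ccccc2)c(OCc2ccccc2)c1
F10 | step 10 | 3,4,5-tris(benzyloxy)benzoyl chloride | ClC(=O)c1cc(OCc2ccccc2)c(OCc2ccccc2)c(OCc2ccccc2)c1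
A1 | alternative 1 | 4-(2-ethoxyethoxy)-5,7,3',4'-tetra-O-benzylcatechin 3-O-[3,4,5-tris(benzyloxy)benzoate] (C4 epimers) | O=C(O[C@H]1C(OCCOCC)c2c(OCc3ccccc3)cc(OCc3ccccc3)cc2O[C@@H]1c1ccc(OCc2ccccc2)c(OCc2ccccc2)c1)c1cc(OCc2ccccc2)c(OCc2ccccc2)c(OCc2ccccc2)c1
A2 | alternative 1 | 5,7,3',4'-tetra-O-benzyl-(+)-catechin 3-O-[3,4,5-tris(benzyloxy)benzoate] | O=C(O[C@H]1Cc2c(OCc3ccccc3)cc(OCc3ccccc3)cc2O[C@@H]1c1ccc(OCc2ccccc2)c(OCc2ccccc2)c1)c1cc(OCc2ccccc2)c(OCc2ccccc2)c(OCc2ccccc2)c1
A3 | alternative 2 | (2R,3S,4R)-4-[4,6-bis(benzyloxy)-2-hydroxy-3-(hydroxymethyl)phenyl]-5,7,3',4'-tetra-O-benzylcatechin 3-O-[3,4,5-tris(benzyloxy)benzoate] | O=C(O[C@H]1[C@H](c2c(OCc3ccccc3)cc(OCc3ccccc3)c(CO)c2O)c2c(OCc3ccccc3)cc(OCc3ccccc3)cc2O[C@@H]1c1ccc(OCc2ccccc2)c(OCc2ccccc2)c1)c1cc(OCc2ccccc2)c(OCc2ccccc2)c(OCc2ccccc2)c1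
A4 | alternative 2 | ortho-quinone methide of A3 (unsubstituted methylidene on ring D) | O=C(O[C@H]1[C@H](C2=C(OCc3ccccc3)C=C(OCc3ccccc3)C(=C)C2=O)c2c(OCc3ccccc3)cc(OCc3ccccc3)cc2O[C@@H]1c1ccc(OCc2ccccc2)c(OCc2ccccc2)c1)c1cc(OCc2ccccc2)c(OCc2ccccc2)c(OCc2ccccc2)c1
A5 | alternative 3 | [3-O-(tert-butyldimethylsilyl)-5,7,3',4'-tetra-O-benzylcatechin-8-yl]boronic acid | OB(O)c1c(OCc2ccccc2)cc(OCc2ccccc2)c2c1O[C@H](c1ccc(OCc3ccccc3)c(OCc3ccccc3)c1)[C@@H](O[Si](C)(C)C(C)(C)C)C2
A6 | alternative 3 | 5,7-bis(benzyloxy)coumarin | O=C1C=Cc2c(OCc3ccccc3)cc(OCc3ccccc3)cc2O1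
A7 | alternative 3 | 4-aryl-5,7-bis(benzyloxy)-3,4-dihydrocoumarin (aryl = C8 of the silylated lower unit; C4 as in 19) | O=C1C[C@H](c2c(OCc3ccccc3)cc(OCc3ccccc3)c3c2O[C@H](c2ccc(OCc4ccccc4)c(OCc4ccccc4)c2)[C@@H](O[Si](C)(C)C(C)(C)C)C3)c2c(OCc3ccccc3)cc(OCc3ccccc3)cc2O1
A8 | alternative 3 | 4-aryl-5,7-bis(benzyloxy)-2-[3,4-bis(benzyloxy)phenyl]-4H-chromene (flav-2-ene; C4 as in 19) | C1(c2ccc(OCc3ccccc3)c(OCc3ccccc3)c2)=C[C@H](c2c(OCc3ccccc3)cc(OCc3ccccc3)c3c2O[C@H](c2ccc(OCc4ccccc4)c(OCc4ccccc4)c2)[C@@H](O[Si](C)(C)C(C)(C)C)C3)c2c(OCc3ccccc3)cc(OCc3ccccc3)cc2O1
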